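**Retrosynthetic overview**

1. The all-E triene is cut between its second and third double bonds (Stille coupling): a vinylstannane carrying ring A (the epoxycyclohexenone with the upper dienamide) and an (E,E)-bromodienamide carrying ring B (the 2-amino-3-hydroxycyclopent-2-enone); the latter comes from the bromodienoic acid and the free aminoenolone by N-acylation.
2. Ring B is a cyclic 1,3-dione in enol form: its N-bearing carbon (C2) sits between a ketone carbon (C1) and an enol carbon (C3) that are bridged by C4H2–C5H2. Cutting C2–C3 (retro-Dieckmann) maps the nitrogen and all five ring carbons onto the amino acid 5-aminolevulinic acid; the benzophenone imine of its methyl ester makes C2 a 2-azaallyl pronucleophile, closes the ring and is hydrolysed off in the same flask.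
3. Ring A: a 2,5-dimethoxyanilide is dearomatised to the quinone monoketal, the free enone C=C is epoxidised under catalyst control (C5, C6), (E)-Bu3SnCH=CHLi adds to the ketone anti to the oxirane (C4), and the ketal is hydrolysed.
4. Upper chain: auxiliary-controlled methylation sets the (6R) centre; a Wittig and a Horner–Wadsworth–Emmons olefination build the (2E,4E)-dienamide directly on the aniline.
5. Ring order: the carbocycle of ring A is bought as an arene (dearomatised in step 7), its oxirane is formed in step 8, ring B is formed in step 13, and no ring is formed afterwards.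

Key step: step 13

Assumption: one of the pseudoenantiomeric N-benzylcinchonidinium and N-benzylcinchoninium chlorides is taken to deliver the (1R,6S) oxirane in step 8; the sense of induction is not assigned in advance, and nothing else changes with the choice.

**Route**

Step 1
Reactants: 1 (4R)-4-benzyl-1,3-oxazolidin-2-one; 2 hexanoyl chloride
Product: 3 (4R)-4-benzyl-3-hexanoyl-1,3-oxazolidin-2-one
Conditions: n-BuLi, THF, −78 °C; then 2, −78 → 0 °C
Reagents that add atoms: none
Why: N-acylation of the lithiated oxazolidinone by an acid chloride is the standard entry to Evans imides.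

Step 2
Reactants: 3 (4R)-4-benzyl-3-hexanoyl-1,3-oxazolidin-2-one
Product: 4 (4R)-4-benzyl-3-[(2R)-2-methylhexanoyl]-1,3-oxazolidin-2-one
Conditions: NaN(SiMe3)2, THF, −78 °C; MeI, −78 °C
Reagents that add atoms: iodomethane, CI
Why: Evans asymmetric alkylation: the chelated (Z)-sodium enolate should be methylated on the face away from the benzyl group, which with the (R)-auxiliary sets the (2R) centre; the minor diastereomer is to be removed by chromatography.

Step 3
Reactants: 4 (4R)-4-benzyl-3-[(2R)-2-methylhexanoyl]-1,3-oxazolidin-2-one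
Product: 5 (2R)-2-methylhexan-1-ol
Conditions: LiBH4, H2O (1 equiv), Et2O, 0 °C
Reagents that add atoms: none
Why: Reductive cleavage of the imide with LiBH4 should release the primary alcohol without touching the α-stereocentre and return the auxiliary.

Step 4
Reactants: 5 (2R)-2-methylhexan-1-ol; 6 2-(triphenyl-λ5-phosphanylidene)propanal
Product: 8 (2E,4R)-2,4-dimethyloct-2-enal, via aldehyde 7 (not isolated)
Conditions: TEMPO (cat.), PhI(OAc)2, CH2Cl2, rt; NaHCO3 wash; then 6, toluene, 80 °C
Reagents that add atoms: none
Why: TEMPO/PhI(OAc)2 oxidation gives the epimerisable aldehyde under non-basic conditions, and the stabilised ylide then olefinates it (Wittig reaction) with the E selectivity expected for α-branched formyl ylides.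

Step 5
Reactants: 9 2,5-dimethoxyaniline; 10 (diethoxyphosphoryl)acetic acid
Product: 11 diethyl {2-[(2,5-dimethoxyphenyl)amino]-2-oxoethyl}phosphonate
Conditions: EDC·HCl, DMAP (cat.), CH2Cl2, rt
Reagents that add atoms: none
Why: Carbodiimide amide coupling of an electron-rich aniline with an unhindered acid.

Step 6
Reactants: 8 (2E,4R)-2,4-dimethyloct-2-enal; 11 diethyl {2-[(2,5-dimethoxyphenyl)amino]-2-oxoethyl}phosphonate
Product: 12 (2E,4E,6R)-N-(2,5-dimethoxyphenyl)-4,6-dimethyldeca-2,4-dienamide
Conditions: NaH, THF, 0 °C → rt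
Reagents that add atoms: none
Why: Horner–Wadsworth–Emmons olefination of an enal with a phosphonoacetamide anion should give the new C2=C3 bond with E geometry and leave the allylic stereocentre alone.

Step 7
Reactants: 12 (2E,4E,6R)-N-(2,5-dimethoxyphenyl)-4,6-dimethyldeca-2,4-dienamide
Product: 13 (2E,4E,6R)-N-(6,6-dimethoxy-3-oxocyclohexa-1,4-dien-1-yl)-4,6-dimethyldeca-2,4-dienamide
Conditions: PhI(OAc)2, MeOH, 0 °C → rt; aqueous work-up
Reagents that add atoms: methanol, CO; water, O
Why: Hypervalent-iodine oxidative dearomatisation of a 2,5-dimethoxyanilide (quinone monoketal formation): the amide nitrogen should direct methanol to the ortho methoxy-bearing carbon, so the ketal ends up next to the N-bearing carbon while the other methoxy carbon becomes the ketone.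

Step 8
Reactants: 13 (2E,4E,6R)-N-(6,6-dimethoxy-3-oxocyclohexa-1,4-dien-1-yl)-4,6-dimethyldeca-2,4-dienamide
Product: 14 (2E,4E,6R)-N-[(1R,6S)-5,5-dimethoxy-2-oxo-7-oxabicyclo[4.1.0]hept-3-en-4-yl]-4,6-dimethyldeca-2,4-dienamide
Conditions: t-BuOOH, NaOH (aq.), N-benzylcinchonidinium or N-benzylcinchoninium chloride (cat., the pseudoenantiomer that gives the (1R,6S) oxirane), toluene, 0 °C → rt
Reagents that add atoms: tert-butyl hydroperoxide, CC(C)(C)OO
Why: Weitz–Scheffer nucleophilic epoxidation under chiral phase-transfer catalysis: only the unsubstituted enone C=C is a good acceptor (the other is a vinylogous amide), and the chiral ammonium–peroxide ion pair selects the diastereotopic face and so sets both oxirane centres; the minor diastereomer is to be removed by crystallisation.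

Step 9
Reactants: 14 (2E,4E,6R)-N-[(1R,6S)-5,5-dimethoxy-2-oxo-7-oxabicyclo[4.1.0]hept-3-en-4-yl]-4,6-dimethyldeca-2,4-dienamide; 15 (E)-1,2-bis(tributylstannyl)ethene
Product: 17 (2E,4E,6R)-N-{(1R,2R,6S)-2-hydroxy-5,5-dimethoxy-2-[(E)-2-(tributylstannyl)ethenyl]-7-oxabicyclo[4.1.0]hept-3-en-4-yl}-4,6-dimethyldeca-2,4-dienamide, via stannylvinyllithium 16 (not isolated)
Conditions: 15, n-BuLi, THF, −78 °C; then 14 (0.4 equiv), −78 °C; H2O quench
Reagents that add atoms: none
Why: Tin–lithium exchange gives the vinyllithium with retention of E geometry; once the first equivalent has deprotonated the amide, 1,2-addition to the ketone should occur anti to the neighbouring oxirane oxygen, which places the new hydroxyl syn to the epoxide as the target requires.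

Step 10
Reactants: 17 (2E,4E,6R)-N-{(1R,2R,6S)-2-hydroxy-5,5-dimethoxy-2-[(E)-2-(tributylstannyl)ethenyl]-7-oxabicyclo[4.1.0]hept-3-en-4-yl}-4,6-dimethyldeca-2,4-dienamide
Product: 18 (2E,4E,6R)-N-{(1S,5R,6R)-5-hydroxy-2-oxo-5-[(E)-2-(tributylstannyl)ethenyl]-7-oxabicyclo[4.1.0]hept-3-en-3-yl}-4,6-dimethyldeca-2,4-dienamide
Conditions: montmorillonite K10, wet CH2Cl2, rt
Reagents that add atoms: water, O
Why: The ketal is vinylogously activated by the enamide nitrogen and should hydrolyse on the mildly acidic clay without ionising the tertiary allylic alcohol, opening the oxirane or protodestannylating the vinylstannane.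

Step 11
Reactants: 19 potassium (1E,3E)-5-oxopenta-1,3-dien-1-olate (glutaconaldehyde potassium salt)
Product: 20 (2E,4E)-5-bromopenta-2,4-dienal
Conditions: PPh3, Br2, CH2Cl2, 0 °C; then 19, 0 °C → rt
Reagents that add atoms: bromine, BrBr
Why: The enolate oxygen is activated by Ph3PBr2 and bromide replaces it by addition–elimination on the vinylogous formyl system, which should give the thermodynamically preferred (E,E)-bromodienal.

Step 12
Reactants: 20 (2E,4E)-5-bromopenta-2,4-dienal
Product: 21 (2E,4E)-5-bromopenta-2,4-dienoic acid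
Conditions: NaClO2, NaH2PO4, 2-methylbut-2-ene, t-BuOH/H2O, rt
Reagents that add atoms: sodium chlorite, [Na+].[O-]Cl=O
Why: Pinnick oxidation converts the enal into the acid without isomerising or attacking the bromodiene, the alkene additive scavenging hypochlorous acid.

Step 13
Reactants: 22 methyl 5-amino-4-oxopentanoate hydrochloride (methyl 5-aminolevulinate hydrochloride); 23 diphenylmethanimine (benzophenone imine)
Product: 26 2-amino-3-hydroxycyclopent-2-en-1-one hydrochloride, via ketimine ester 24 (not isolated), via potassium enolate 25 (not isolated)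
Conditions: 23, CH2Cl2, rt, filter, evaporate; KOt-Bu, THF (0.05 M), 0 °C → rt; then HCl (2 M aq.), rt
Reagents that add atoms: hydrogen chloride, Cl
Why: Transimination turns the amine salt into ketimine 24, whose CH2 between the imine nitrogen and the ketone is deprotonated by KOt-Bu to a delocalised 2-azaallyl/enolate anion; this carbon attacks the ester carbonyl, methoxide leaves, and the 2-imino-1,3-dione is at once deprotonated to the vinylogous carboxylate 25, which makes the closure irreversible, before aqueous HCl hydrolyses the imine and delivers 26 while benzophenone is extracted away. The closest known reaction types are the Dieckmann (intramolecular Claisen) condensation of 4-oxoalkanoates to 2-substituted cyclopentane-1,3-diones and the C-acylation of benzophenone Schiff-base (O'Donnell) anions, and the imine plays the part that pyridoxal phosphate plays when 5-aminolevulinate is cyclised in biosynthesis. Ring B is closed in the 5-exo-trig mode at the ester carbonyl; because the charge can rest on the exocyclic C=N unit, the carbanion can reach the Bürgi–Dunitz trajectory with the ring ketone twisted out of conjugation, whereas the enolate of an N-acyl analogue would have to close in the strained 5-(enolendo)-exo-trig mode. No stereocentre is formed, the product being an achiral and tautomerically symmetric 1,3-dione. The step needs C- over O-acylation and ring closure over self-condensation: O-acylation to the enol lactone is reversible in the presence of methoxide while C-acylation is drained by enolate formation, the imine nitrogen carries no hydrogen so that lactam formation and pyrazine-type dimerisation of the amino ketone are blocked, and dilution favours the intramolecular path.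

Step 14
Reactants: 21 (2E,4E)-5-bromopenta-2,4-dienoic acid; 26 2-amino-3-hydroxycyclopent-2-en-1-one hydrochloride
Product: 28 (2E,4E)-5-bromo-N-(2-hydroxy-5-oxocyclopent-1-en-1-yl)penta-2,4-dienamide, via acid chloride 27 (not isolated)
Conditions: (COCl)2, DMF (cat.), CH2Cl2, 0 °C → rt; then 26, pyridine, DMF, 0 °C → rt
Reagents that add atoms: none
Why: N-acylation of the liberated aminoenolone by the acid chloride; any O-acylated enol ester should pass its acyl group on to nitrogen under the basic conditions, the amide being the thermodynamic product.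

Step 15
Reactants: 18 (2E,4E,6R)-N-{(1S,5R,6R)-5-hydroxy-2-oxo-5-[(E)-2-(tributylstannyl)ethenyl]-7-oxabicyclo[4.1.0]hept-3-en-3-yl}-4,6-dimethyldeca-2,4-dienamide; 28 (2E,4E)-5-bromo-N-(2-hydroxy-5-oxocyclopent-1-en-1-yl)penta-2,4-dienamide
Product: 29 (2E,4E,6R)-N-[(1S,5S,6R)-5-hydroxy-5-{(1E,3E,5E)-7-[(2-hydroxy-5-oxocyclopent-1-en-1-yl)amino]-7-oxohepta-1,3,5-trien-1-yl}-2-oxo-7-oxabicyclo[4.1.0]hept-3-en-3-yl]-4,6-dimethyldeca-2,4-dienamide (CNP0262080.2)
Conditions: PdCl2(MeCN)2 (cat.), DMF, rt, dark
Reagents that add atoms: none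
Why: Stille coupling: the ligand-free divalent palladium salt is reduced in situ to zerovalent palladium, which inserts into the C–Br bond, and transmetalation and reductive elimination join the two alkenyl partners with retention of both geometries under neutral conditions that the epoxyenone, the tertiary alcohol and the acidic enol should tolerate.

**Compound list**

1 | (4R)-4-benzyl-1,3-oxazolidin-2-one | O=C1N[C@H](Cc2ccccc2)CO1 | starting material
2 | hexanoyl chloride | CCCCCC(Cl)=O | starting material
3 | (4R)-4-benzyl-3-hexanoyl-1,3-oxazolidin-2-one | CCCCCC(=O)N1[C@H](Cc2ccccc2)COC1=O | intermediate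
4 | (4R)-4-benzyl-3-[(2R)-2-methylhexanoyl]-1,3-oxazolidin-2-one | CCCC[C@@H](C)C(=O)N1[C@H](Cc2ccccc2)COC1=O | intermediate
5 | (2R)-2-methylhexan-1-ol | CCCC[C@@H](C)CO | intermediate
6 | 2-(triphenyl-λ5-phosphanylidene)propanal | CC(C=O)=P(c1ccccc1)(c1ccccc1)c1ccccc1 | starting material
7 | (2R)-2-methylhexanal | CCCC[C@@H](C)C=O | intermediate
8 | (2E,4R)-2,4-dimethyloct-2-enal | CCCC[C@@H](C)/C=C(C)/C=O | intermediate
9 | 2,5-dimethoxyaniline | COc1ccc(OC)c(N)c1 | starting material
10 | (diethoxyphosphoryl)acetic acid | CCOP(=O)(CC(=O)O)OCC | starting material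
11 | diethyl {2-[(2,5-dimethoxyphenyl)amino]-2-oxoethyl}phosphonate | CCOP(=O)(CC(=O)Nc1cc(OC)ccc1OC)OCC | intermediate
12 | (2E,4E,6R)-N-(2,5-dimethoxyphenyl)-4,6-dimethyldeca-2,4-dienamide | CCCC[C@@H](C)/C=C(C)/C=C/C(=O)Nc1cc(OC)ccc1OC | intermediate
13 | (2E,4E,6R)-N-(6,6-dimethoxy-3-oxocyclohexa-1,4-dien-1-yl)-4,6-dimethyldeca-2,4-dienamide | CCCC[C@@H](C)/C=C(C)/C=C/C(=O)NC1=CC(=O)C=CC1(OC)OC | intermediate
14 | (2E,4E,6R)-N-[(1R,6S)-5,5-dimethoxy-2-oxo-7-oxabicyclo[4.1.0]hept-3-en-4-yl]-4,6-dimethyldeca-2,4-dienamide | CCCC[C@@H](C)/C=C(C)/C=C/C(=O)NC1=CC(=O)[C@@H]2O[C@@H]2C1(OC)OC | intermediate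
15 | (E)-1,2-bis(tributylstannyl)ethene | CCCC[Sn](CCCC)(CCCC)/C=C/[Sn](CCCC)(CCCC)CCCC | starting material
16 | (E)-2-(tributylstannyl)ethenyllithium | [Li]/C=C/[Sn](CCCC)(CCCC)CCCC | intermediate
17 | (2E,4E,6R)-N-{(1R,2R,6S)-2-hydroxy-5,5-dimethoxy-2-[(E)-2-(tributylstannyl)ethenyl]-7-oxabicyclo[4.1.0]hept-3-en-4-yl}-4,6-dimethyldeca-2,4-dienamide | CCCC[C@@H](C)/C=C(C)/C=C/C(=O)NC1=C[C@@](O)(/C=C/[Sn](CCCC)(CCCC)CCCC)[C@@H]2O[C@@H]2C1(OC)OC | intermediate
18 | (2E,4E,6R)-N-{(1S,5R,6R)-5-hydroxy-2-oxo-5-[(E)-2-(tributylstannyl)ethenyl]-7-oxabicyclo[4.1.0]hept-3-en-3-yl}-4,6-dimethyldeca-2,4-dienamide | CCCC[C@@H](C)/C=C(C)/C=C/C(=O)NC1=C[C@@](O)(/C=C/[Sn](CCCC)(CCCC)CCCC)[C@@H]2O[C@@H]2C1=O | intermediate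
19 | potassium (1E,3E)-5-oxopenta-1,3-dien-1-olate (glutaconaldehyde potassium salt) | [K+].[O-]/C=C/C=C/C=O | starting material
20 | (2E,4E)-5-bromopenta-2,4-dienal | O=C/C=C/C=C/Br | intermediate
21 | (2E,4E)-5-bromopenta-2,4-dienoic acid | OC(=O)/C=C/C=C/Br | intermediate
22 | methyl 5-amino-4-oxopentanoate hydrochloride | Cl.COC(=O)CCC(=O)CN | starting material
23 | diphenylmethanimine (benzophenone imine) | N=C(c1ccccc1)c1ccccc1 | starting material
24 | methyl 5-[(diphenylmethylidene)amino]-4-oxopentanoate | COC(=O)CCC(=O)CN=C(c1ccccc1)c1ccccc1 | intermediate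
25 | potassium 2-[(diphenylmethylidene)amino]-3-oxocyclopent-1-en-1-olate | [K+].[O-]C1=C(N=C(c2ccccc2)c2ccccc2)C(=O)CC1 | intermediate
26 | 2-amino-3-hydroxycyclopent-2-en-1-one hydrochloride | Cl.NC1=C(O)CCC1=O | intermediate
27 | (2E,4E)-5-bromopenta-2,4-dienoyl chloride | ClC(=O)/C=C/C=C/Br | intermediate
28 | (2E,4E)-5-bromo-N-(2-hydroxy-5-oxocyclopent-1-en-1-yl)penta-2,4-dienamide | O=C(/C=C/C=C/Br)NC1=C(O)CCC1=O | intermediate
29 | (2E,4E,6R)-N-[(1S,5S,6R)-5-hydroxy-5-{(1E,3E,5E)-7-[(2-hydroxy-5-oxocyclopent-1-en-1-yl)amino]-7-oxohepta-1,3,5-trien-1-yl}-2-oxo-7-oxabicyclo[4.1.0]hept-3-en-3-yl]-4,6-dimethyldeca-2,4-dienamide | CCCC[C@@H](C)/C=C(C)/C=C/C(=O)NC1=C[C@@](O)(/C=C/C=C/C=C/C(=O)NC2=C(O)CCC2=O)[C@@H]2O[C@@H]2C1=O | target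

**Count**

Total step count: 15. Longest linear sequence: 10 steps (steps 1, 2, 3, 4, 6, 7, 8, 9, 10, 15).

**Steps most likely to fail and fallbacks**

Step 13. What may go wrong: the anion of the ketimine may shuttle protons (1,3-prototropy to the isomeric aldimine) or condense intermolecularly faster than it closes the ring, or incomplete transimination may leave free amino ketone that dimerises. The fallback sets out from 22 and comes back at 26. Compound 22 is treated with Boc2O and NaHCO3 in THF/H2O to give methyl 5-[(tert-butoxycarbonyl)amino]-4-oxopentanoate F1. Since F1 carries no sensitive group, it can be forced through the classical alkoxide Dieckmann condensation of a 4-oxo ester (KOt-Bu, toluene, 80–110 °C) to tert-butyl (2-hydroxy-5-oxocyclopent-1-en-1-yl)carbamate F2, and HCl in dioxane then removes the carbamate to give 26.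

Step 8. What may go wrong: insufficient discrimination of the diastereotopic faces by the phase-transfer catalyst, leaving a mixture of oxirane diastereomers that cannot be purified by crystallisation. The fallback sets out from 13 and comes back at 14. Epoxidation without chiral catalyst (t-BuOOH, DBU, THF) gives 14 together with (2E,4E,6R)-N-[(1S,6R)-5,5-dimethoxy-2-oxo-7-oxabicyclo[4.1.0]hept-3-en-4-yl]-4,6-dimethyldeca-2,4-dienamide F3. Because the (6R) side chain makes the two products diastereomers and not enantiomers, they are separated by preparative HPLC (on a chiral stationary phase if needed), and 14 goes on to step 9.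

Step 15. What may go wrong: protodestannylation of the vinylstannane by the acidic enol of the coupling partner, or degradation of the epoxyenone before transmetalation. The fallback sets out from 17 (with 28) and comes back at 29. The coupling is moved before the deketalisation: 17, which has no enone, is coupled with 28 (PdCl2(MeCN)2, DMF, rt) to (2E,4E,6R)-N-[(1R,2S,6S)-2-hydroxy-2-{(1E,3E,5E)-7-[(2-hydroxy-5-oxocyclopent-1-en-1-yl)amino]-7-oxohepta-1,3,5-trien-1-yl}-5,5-dimethoxy-7-oxabicyclo[4.1.0]hept-3-en-4-yl]-4,6-dimethyldeca-2,4-dienamide F4, and montmorillonite K10 in wet CH2Cl2 then unveils the ketone to give 29.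

**Further compounds**

F1 | step 13 | methyl 5-[(tert-butoxycarbonyl)amino]-4-oxopentanoate | COC(=O)CCC(=O)CNC(=O)OC(C)(C)C
F2 | step 13 | tert-butyl (2-hydroxy-5-oxocyclopent-1-en-1-yl)carbamate | CC(C)(C)OC(=O)NC1=C(O)CCC1=O
F3 | step 8 | (2E,4E,6R)-N-[(1S,6R)-5,5-dimethoxy-2-oxo-7-oxabicyclo[4.1.0]hept-3-en-4-yl]-4,6-dimethyldeca-2,4-dienamide | CCCC[C@@H](C)/C=C(C)/C=C/C(=O)NC1=CC(=O)[C@H]2O[C@H]2C1(OC)OC
F4 | step 15 | (2E,4E,6R)-N-[(1R,2S,6S)-2-hydroxy-2-{(1E,3E,5E)-7-[(2-hydroxy-5-oxocyclopent-1-en-1-yl)amino]-7-oxohepta-1,3,5-trien-1-yl}-5,5-dimethoxy-7-oxabicyclo[4.1.0]hept-3-en-4-yl]-4,6-dimethyldeca-2,4-dienamide | CCCC[C@@H](C)/C=C(C)/C=C/C(=O)NC1=C[C@@](O)(/C=C/C=C/C=C/C(=O)NC2=C(O)CCC2=O)[C@@H]2O[C@@H]2C1(OC)OC
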